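**Plan**
- Cuts, in order: the four Si–O bonds; C2–C3 of ring C; O1–C2, which separates a ring-A acetophenone from vanillin. Then C8–CH2 (prenyl, made from an allyl group) and C6–CH2 (hydroxyethyl arm, made from an allyl group), back to phloroacetophenone.
- Enabling feature: C2 is bonded to O1 and is benzylic to ring B, whose 4'-oxygen lies para to it, so C2 can exist as a flat, doubly stabilised oxocarbenium ion. C3 is the α-carbon of the C4 ketone on C4a, next to C8a–O1, so as an enol silane it can reach C2 only by forming the six-membered ring C.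
- Forward: rings A and B are bought. Ring A receives the O7 silyl ether, the C6 arm (Mitsunobu, Claisen, cleavage), a temporary seven-membered silylene ring O5–Si–O(arm), and the C8 prenyl group (Mitsunobu, Claisen, metathesis). O1 is then the only free phenol.
- O1 is joined to C2 as a racemic O-aryl O-methyl acetal of silylated vanillin, C4 becomes its enol silane, and ring C closes last.
- Stereochemistry: C2 is the only stereocentre. Ionisation erases it, the chiral counter-anion sets it as (S) during ring closure, and base-free desilylation preserves it.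

Key step: step 13

Assumption: the sense of induction of the confined acid cannot be predicted. The catalyst antipode that delivers (2S) is chosen after a test run, since both antipodes are accessible from (R)- or (S)-BINOL.

Step 1
Reactants: 1 2,4,6-trihydroxyacetophenone
Product: 2 2,6-dihydroxy-4-(triisopropylsilyloxy)acetophenone
Conditions: TIPSCl (1.0 equiv), imidazole, DMF, 0 °C
Reagents that add atoms: triisopropylsilyl chloride, CC(C)[Si](Cl)(C(C)C)C(C)C
Why: Regioselective silyl ether formation should stop at the 4-OH, which is the most acidic hydroxyl and the only one neither hydrogen-bonded to nor crowded by the acetyl group.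

Step 2
Reactants: 2 2,6-dihydroxy-4-(triisopropylsilyloxy)acetophenone, 3 allyl alcohol
Product: 4 2-allyloxy-6-hydroxy-4-(triisopropylsilyloxy)acetophenone
Conditions: PPh3, DIAD, THF, 0 °C → rt
Reagents that add atoms: none
Why: Mitsunobu etherification is neutral and spares the base-labile aryl silyl ether, and after the first alkylation the remaining ortho-hydroxyl is locked in a hydrogen bond to the carbonyl, which should hold the reaction at the mono-ether.

Step 3
Reactants: 4 2-allyloxy-6-hydroxy-4-(triisopropylsilyloxy)acetophenone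
Product: 5 3-allyl-2,6-dihydroxy-4-(triisopropylsilyloxy)acetophenone
Conditions: PhNEt2, 190 °C (sealed tube)
Reagents that add atoms: none
Why: The aromatic Claisen rearrangement moves the allyl group to a ring CH between two oxygens, and because the product has identical hydroxyls at C2 and C6, both conceivable termini (C3 or C5) give the same compound.

Step 4
Reactants: 5 3-allyl-2,6-dihydroxy-4-(triisopropylsilyloxy)acetophenone
Product: 7 2,6-dihydroxy-3-(2-hydroxyethyl)-4-(triisopropylsilyloxy)acetophenone, via arylacetaldehyde 6 (not isolated)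
Conditions: OsO4 (cat), NaIO4, 2,6-lutidine, dioxane/H2O, rt; extractive work-up; NaBH4, THF/MeOH, −20 °C
Reagents that add atoms: osmium tetroxide, O=[Os](=O)(=O)=O (catalytic oxygen carrier); sodium periodate, [Na+].[O-]I(=O)(=O)=O (terminal oxygen source)
Why: Lemieux–Johnson cleavage removes the terminal CH2, and borohydride then reduces the aldehyde (drawn from its lactol equilibrium) much faster than the doubly chelated, electron-rich aryl ketone.

Step 5
Reactants: 7 2,6-dihydroxy-3-(2-hydroxyethyl)-4-(triisopropylsilyloxy)acetophenone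
Product: 8 1-[2,2-di-tert-butyl-8-hydroxy-6-(triisopropylsilyloxy)-4,5-dihydro-1,3,2-benzodioxasilepin-9-yl]ethanone (O2 and the arm oxygen of 7 bridged by Si(t-Bu)2)
Conditions: t-Bu2Si(OTf)2 (1.05 equiv), 2,6-lutidine, CH2Cl2 (dilute), −20 → 0 °C
Reagents that add atoms: di-tert-butylsilyl bis(trifluoromethanesulfonate), CC(C)(C)[Si](OS(=O)(=O)C(F)(F)F)(OS(=O)(=O)C(F)(F)F)C(C)(C)C
Why: In this cyclic silylene protection of a 1,4-related diol the primary alcohol is silylated first, and the second Si–OTf bond can reach only the neighbouring O2, because O4 is blocked and O6 lies para to the arm, so O6–H (the future O1) stays free.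

Step 6
Reactants: 8 silylene phenol, 3 allyl alcohol
Product: 9 1-[8-allyloxy-2,2-di-tert-butyl-6-(triisopropylsilyloxy)-4,5-dihydro-1,3,2-benzodioxasilepin-9-yl]ethanone
Conditions: PPh3, DIAD, THF/toluene, 0 °C → rt
Reagents that add atoms: none
Why: Mitsunobu etherification of the single remaining chelated phenol is well known for 2-hydroxy-4,6-dioxygenated acetophenones and again avoids base.

Step 7
Reactants: 9 allyl ether
Product: 10 1-[7-allyl-2,2-di-tert-butyl-8-hydroxy-6-(triisopropylsilyloxy)-4,5-dihydro-1,3,2-benzodioxasilepin-9-yl]ethanone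
Conditions: PhNEt2, 190–200 °C (sealed tube)
Reagents that add atoms: none
Why: This aromatic Claisen rearrangement has one open terminus only, the ring CH ortho to the ether oxygen (future C8), since the other ortho carbon bears the acetyl group and the para carbon bears the tethered arm.

Step 8
Reactants: 10 C-allyl phenol, 11 2-methyl-2-butene
Product: 12 1-[2,2-di-tert-butyl-8-hydroxy-7-(3-methylbut-2-enyl)-6-(triisopropylsilyloxy)-4,5-dihydro-1,3,2-benzodioxasilepin-9-yl]ethanone
Conditions: Grubbs II (5 mol %), 2-methyl-2-butene/CH2Cl2, 40 °C (sealed tube)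
Reagents that add atoms: none
Why: Olefin cross-metathesis of a terminal allylarene in excess trisubstituted alkene is the standard allyl-to-prenyl conversion and is driven by loss of a volatile alkene.

Step 9
Reactants: 13 vanillin
Product: 14 4-(tert-butyldimethylsilyloxy)-3-methoxybenzaldehyde
Conditions: TBSCl, imidazole, CH2Cl2, rt
Reagents that add atoms: tert-butyldimethylsilyl chloride, CC(C)(C)[Si](C)(C)Cl
Why: This is routine silyl ether formation on an unhindered, acidic phenol.

Step 10
Reactants: 14 4-(tert-butyldimethylsilyloxy)-3-methoxybenzaldehyde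
Product: 15 4-(tert-butyldimethylsilyloxy)-3-methoxybenzaldehyde dimethyl acetal
Conditions: HC(OMe)3, PPTS (cat), MeOH, rt; Et3N quench
Reagents that add atoms: trimethyl orthoformate, COC(OC)OC
Why: Acid-catalysed acetalisation is driven by the orthoester as water scavenger, and the aryl silyl ether tolerates the weak acid.

Step 11
Reactants: 12 prenyl phenol, 15 dimethyl acetal
Product: 17 rac-1-{8-[(4-tert-butyldimethylsilyloxy-3-methoxyphenyl)(methoxy)methoxy]-2,2-di-tert-butyl-7-(3-methylbut-2-enyl)-6-(triisopropylsilyloxy)-4,5-dihydro-1,3,2-benzodioxasilepin-9-yl}ethanone, via alpha-chloro ether 16 (not isolated)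
Conditions: 15, AcCl, ZnBr2 (cat), toluene, 0 °C → rt, volatiles evaporated; 12, NaH, THF, 0 °C, then 16, −40 → 0 °C; cold aq NaHCO3, basic alumina
Reagents that add atoms: none
Why: Zinc(II)-catalysed acetal–acyl chloride exchange gives the alpha-chloro ether, which alkylates the only free phenoxide on oxygen as chloromethyl methyl ether does (Williamson-type alkylation by an alpha-halo ether), and the new acetal carbon is racemic by design.

Step 12
Reactants: 17 rac-mixed acetal ketone
Product: 18 rac-triethylsilyl enol ether of 17 (the acetyl group becomes C(=CH2)OSiEt3)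
Conditions: KHMDS, THF, −78 °C; TESCl, −78 → −40 °C; pentane/cold aq NaHCO3, Et3N-deactivated silica, high vacuum
Reagents that add atoms: chlorotriethylsilane, CC[Si](Cl)(CC)CC
Why: Kinetic deprotonation of the only enolisable position and O-silylation of the potassium enolate with a chlorosilane give the enol silane under strictly basic conditions, whereas a silyl triflate/amine protocol would ionise the acetal.

Step 13
Reactants: 18 rac-acetal enol silane
Product: 20 (2S)-4'-O-TBS-7-O-TIPS-O5,O(arm)-(di-tert-butylsilylene)laxiflorin, via oxocarbenium ion 19 (not isolated)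
Conditions: confined BINOL-derived imidodiphosphorimidate (IDPi) Brønsted acid (5 mol %), toluene (0.01 M), −78 °C; Et3N quench at −78 °C
Reagents that add atoms: none
Why: Proposed new method: a trace of 18 silylates the acid, the resulting silylium–imidodiphosphorimidate pair transfers Et3Si+ to the exposed and more basic methoxy oxygen, and loss of MeOSiEt3 leaves the planar O1=C2 oxocarbenium ion 19, stabilised by the para-silyloxy B ring and paired with the chiral anion, so that both enantiomers of the acetal merge into one intermediate. C3 of the enol silane then bonds to C2 and the silyl group on the C4 oxygen passes back to the anion, which restarts the cycle. The closest known reaction types are Mukaiyama-type additions of enol silanes to acetal-derived oxocarbenium ions under asymmetric counter-anion-directed silylium catalysis and the Petasis–Ferrier oxocarbenium–enolate ring closure; neither has been shown for an aryloxy-substituted cation or for a chromanone ring. Ring C closes in the 6-(enolendo)-endo-trig mode, the only ring size that the C4–C4a–C8a link allows. C2 is the only new stereocentre and, the substrate being otherwise achiral, its (S) configuration depends solely on which face of the cation the confined anion leaves open. The step needs loss of methoxide rather than of the O1 aryloxide and attack by the enol silane rather than by the C8 prenyl alkene (oxonia-Prins): O1 is shielded by the prenyl group and the silyloxyvinyl carbon and is a poorer leaving group now that C4 is no longer a carbonyl, wrong-way ionisation is reversible and leads on only through a bimolecular addition that high dilution disfavours, and an enol silane is far more nucleophilic than a trisubstituted alkene.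

Step 14
Reactants: 20 protected (2S)-flavanone
Product: 21 laxiflorin, (2S)-5,7-dihydroxy-2-(4-hydroxy-3-methoxyphenyl)-6-(2-hydroxyethyl)-8-(3-methylbut-2-enyl)chroman-4-one
Conditions: HF·pyridine, pyridine/THF, 0 °C → rt (polypropylene vessel); pH 6 buffer
Reagents that add atoms: none
Why: Fluoride-mediated desilylation in a weakly acidic buffered medium cleaves all four Si–O bonds, and the absence of base prevents retro-oxa-Michael opening of ring C, so C2 should keep its configuration.

**Compound list**
1 | 2,4,6-trihydroxyacetophenone | CC(=O)c1c(O)cc(O)cc1O | starting material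
2 | 2,6-dihydroxy-4-(triisopropylsilyloxy)acetophenone | CC(=O)c1c(O)cc(O[Si](C(C)C)(C(C)C)C(C)C)cc1O | intermediate
3 | allyl alcohol | C=CCO | starting material
4 | 2-allyloxy-6-hydroxy-4-(triisopropylsilyloxy)acetophenone | CC(=O)c1c(O)cc(O[Si](C(C)C)(C(C)C)C(C)C)cc1OCC=C | intermediate
5 | 3-allyl-2,6-dihydroxy-4-(triisopropylsilyloxy)acetophenone | CC(=O)c1c(O)cc(O[Si](C(C)C)(C(C)C)C(C)C)c(CC=C)c1O | intermediate
6 | [3-acetyl-2,4-dihydroxy-6-(triisopropylsilyloxy)phenyl]acetaldehyde (in equilibrium with its lactol) | CC(=O)c1c(O)cc(O[Si](C(C)C)(C(C)C)C(C)C)c(CC=O)c1O | intermediate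
7 | 2,6-dihydroxy-3-(2-hydroxyethyl)-4-(triisopropylsilyloxy)acetophenone | CC(=O)c1c(O)cc(O[Si](C(C)C)(C(C)C)C(C)C)c(CCO)c1O | intermediate
8 | 1-[2,2-di-tert-butyl-8-hydroxy-6-(triisopropylsilyloxy)-4,5-dihydro-1,3,2-benzodioxasilepin-9-yl]ethanone | CC(=O)c1c(O)cc(O[Si](C(C)C)(C(C)C)C(C)C)c2CCO[Si](C(C)(C)C)(C(C)(C)C)Oc12 | intermediate
9 | 8-O-allyl ether of 8 | CC(=O)c1c(OCC=C)cc(O[Si](C(C)C)(C(C)C)C(C)C)c2CCO[Si](C(C)(C)C)(C(C)(C)C)Oc12 | intermediate
10 | 7-allyl derivative of 8 | CC(=O)c1c(O)c(CC=C)c(O[Si](C(C)C)(C(C)C)C(C)C)c2CCO[Si](C(C)(C)C)(C(C)(C)C)Oc12 | intermediate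
11 | 2-methyl-2-butene | CC=C(C)C | starting material
12 | 7-(3-methylbut-2-enyl) derivative of 8 | CC(=O)c1c(O)c(CC=C(C)C)c(O[Si](C(C)C)(C(C)C)C(C)C)c2CCO[Si](C(C)(C)C)(C(C)(C)C)Oc12 | intermediate
13 | vanillin | COc1cc(C=O)ccc1O | starting material
14 | 4-(tert-butyldimethylsilyloxy)-3-methoxybenzaldehyde | COc1cc(C=O)ccc1O[Si](C)(C)C(C)(C)C | intermediate
15 | 4-(tert-butyldimethylsilyloxy)-3-methoxybenzaldehyde dimethyl acetal | COc1cc(C(OC)OC)ccc1O[Si](C)(C)C(C)(C)C | intermediate
16 | rac-tert-butyl{4-[chloro(methoxy)methyl]-2-methoxyphenoxy}dimethylsilane | COc1cc(C(Cl)OC)ccc1O[Si](C)(C)C(C)(C)C | intermediate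
17 | rac-O-aryl O-methyl acetal of 14 on the free phenol oxygen of 12 (ketone) | COc1cc(C(OC)Oc2c(CC=C(C)C)c(O[Si](C(C)C)(C(C)C)C(C)C)c3CCO[Si](C(C)(C)C)(C(C)(C)C)Oc3c2C(C)=O)ccc1O[Si](C)(C)C(C)(C)C | intermediate
18 | rac-triethylsilyl enol ether of 17 | COc1cc(C(OC)Oc2c(CC=C(C)C)c(O[Si](C(C)C)(C(C)C)C(C)C)c3CCO[Si](C(C)(C)C)(C(C)(C)C)Oc3c2C(=C)O[Si](CC)(CC)CC)ccc1O[Si](C)(C)C(C)(C)C | intermediate
19 | O1=C2 oxocarbenium ion (cation of the ion pair with the catalyst anion) | COc1cc(C=[O+]c2c(CC=C(C)C)c(O[Si](C(C)C)(C(C)C)C(C)C)c3CCO[Si](C(C)(C)C)(C(C)(C)C)Oc3c2C(=C)O[Si](CC)(CC)CC)ccc1O[Si](C)(C)C(C)(C)C | intermediate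
20 | (2S)-4'-O-TBS-7-O-TIPS-O5,O(arm)-(di-tert-butylsilylene)laxiflorin | COc1cc([C@@H]2CC(=O)c3c4O[Si](C(C)(C)C)(C(C)(C)C)OCCc4c(O[Si](C(C)C)(C(C)C)C(C)C)c(CC=C(C)C)c3O2)ccc1O[Si](C)(C)C(C)(C)C | intermediate
21 | laxiflorin, (2S) | COc1cc([C@@H]2CC(=O)c3c(O)c(CCO)c(O)c(CC=C(C)C)c3O2)ccc1O | target

Total step count: 14. Longest linear sequence: 12 (steps 1–8 and 11–14).

**Steps most likely to fail**

Step 13.
- What may go wrong: the large, heavily silylated cation may sit loosely against the confined anion and give poor facial discrimination. The acetal may ionise the wrong way by loss of the O1 aryloxide and then react bimolecularly. Re-ionisation of the C2–O1 bond of the product may erode the enantiomeric purity.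
- Fallback (known chemistry): C2–C1' is formed instead of C2–C3. Setting out from 12, condensation with N,N-dimethylformamide dimethyl acetal (toluene, 90 °C) should give the (E)-3-(dimethylamino)propenone enaminone F1. Warm acetic acid closes this to the 2,3-unsubstituted chromone F2.
- A rhodium(I)/chiral diene-catalysed Hayashi–Miyaura 1,4-addition then sets C2 under ligand control and comes back to the route at 20. The aryl donor is 2-[4-(tert-butyldimethylsilyloxy)-3-methoxyphenyl]-4,4,5,5-tetramethyl-1,3,2-dioxaborolane F3, made from commercial 4-hydroxy-3-methoxyphenylboronic acid pinacol ester with TBSCl and imidazole.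

Step 11.
- What may go wrong: the electron-rich alpha-chloro ether may ionise prematurely. The mixed acetal may do the same, because its aryloxide is a good leaving group while C4 is still a ketone. Either event leads to hydrolysis during work-up or handling.
- Fallback: the covalent halide is replaced by a salt-type oxocarbenium reservoir formed under weakly basic conditions. Setting out from 15 and 12, treating 15 with TESOTf and 2,4,6-collidine (CH2Cl2, 0 °C) should give N-[(4-tert-butyldimethylsilyloxy-3-methoxyphenyl)(methoxy)methyl]-2,4,6-collidinium triflate F4. Adding the sodium salt of 12 displaces the pyridine base and comes back to the route at 17.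

Step 4.
- What may go wrong: the unprotected, electron-rich resorcinol ring may be over-oxidised, the lactol may dehydrate to a benzofuran, or the silyl group may migrate from the aryl oxygen to the arm oxygen during the borohydride stage.
- Fallback: the arm is built without an oxidant or an aldehyde. Setting out from 2, mono-iodination with N-iodosuccinimide should give 3-iodo-2,6-dihydroxy-4-(triisopropylsilyloxy)acetophenone F5. Stille coupling with tributyl(vinyl)stannane then gives 2,6-dihydroxy-4-(triisopropylsilyloxy)-3-vinylacetophenone F6.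
- Iridium-catalysed anti-Markovnikov hydroboration with pinacolborane gives the primary 2-arylethyl pinacolboronate F7, and sodium perborate oxidation comes back to the route at 7, replacing steps 2–4.

**Further compounds**
F1 | step 13 | (E)-3-(dimethylamino)-1-aryl-prop-2-en-1-one derived from 12 | CN(C)/C=C/C(=O)c1c(O)c(CC=C(C)C)c(O[Si](C(C)C)(C(C)C)C(C)C)c2CCO[Si](C(C)(C)C)(C(C)(C)C)Oc12
F2 | step 13 | 7-O-TIPS-O5,O(arm)-(di-tert-butylsilylene)-6-(2-oxyethyl)-8-prenylchromone | O=c1ccoc2c(CC=C(C)C)c(O[Si](C(C)C)(C(C)C)C(C)C)c3CCO[Si](C(C)(C)C)(C(C)(C)C)Oc3c12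
F3 | step 13 | 2-[4-(tert-butyldimethylsilyloxy)-3-methoxyphenyl]-4,4,5,5-tetramethyl-1,3,2-dioxaborolane | COc1cc(B2OC(C)(C)C(C)(C)O2)ccc1O[Si](C)(C)C(C)(C)C
F4 | step 11 | N-[(4-tert-butyldimethylsilyloxy-3-methoxyphenyl)(methoxy)methyl]-2,4,6-collidinium triflate (racemic) | COc1cc(C(OC)[n+]2c(C)cc(C)cc2C)ccc1O[Si](C)(C)C(C)(C)C.[O-]S(=O)(=O)C(F)(F)F
F5 | step 4 | 3-iodo-2,6-dihydroxy-4-(triisopropylsilyloxy)acetophenone | CC(=O)c1c(O)cc(O[Si](C(C)C)(C(C)C)C(C)C)c(I)c1O
F6 | step 4 | 2,6-dihydroxy-4-(triisopropylsilyloxy)-3-vinylacetophenone | CC(=O)c1c(O)cc(O[Si](C(C)C)(C(C)C)C(C)C)c(C=C)c1O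
F7 | step 4 | 2,6-dihydroxy-3-[2-(4,4,5,5-tetramethyl-1,3,2-dioxaborolan-2-yl)ethyl]-4-(triisopropylsilyloxy)acetophenone | CC(=O)c1c(O)cc(O[Si](C(C)C)(C(C)C)C(C)C)c(CCB2OC(C)(C)C(C)(C)O2)c1O
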